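**Retrosynthetic overview**
- The target is read as a 6,7:8,15-diseco-ent-kauranoid. The last disconnection is conjugate reduction of a C8=C9 unsaturated spiro-lactone, which sets C8 and C9.
- That lactone and the ether bridge come from one flask: C6–OH unmasking, oxa-Michael addition to C3 of the C1 enone (3,6-ether), C10 hydroxymethylation, then attack of the C20 hydroxyl on the C7 ester (7,20-lactone). These are the two heterocyclisations of the presumed biogenesis.
- The seco keto ester comes from a three-component union at C5/C10/C9: 4,4-dimethylcyclohexadienone (ring A), a silylmethyl Grignard reagent (C6 as masked CH2OH) and a ring C enol triflate.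
- The ring C enol triflate comes from (+)-nopinone: C3 carboxylation, cyclobutane cleavage (pinane C5 becomes C13), and isopropenyl to (R)-propanoic acid (C16 by asymmetric hydrogenation).
- Ring order: carbocycles A and C are taken from the dienone and the pinane; then the ether ring, then the lactone ring, then C8/C9.

Assumption: (1R,5S)-(+)-nopinone and (chloromethyl)(dimethyl)(propan-2-yloxy)silane are bought as such; atom labels follow ent-kaurane numbering (C1 ketone, C3 and C6 ether carbons, C7 lactone C=O, C10 spiro carbon, C13 ring C carbon bearing the C16 propanoic acid, C20 lactone OCH2), in which the target is 3S,5S,8S,9R,10S,13R,16R.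

**Step 1**
Reactants: 1 4,4-dimethylcyclohex-2-en-1-one
Product: 2 4,4-dimethylcyclohexa-2,5-dien-1-one
Conditions: DDQ (1.3 equiv), TsOH (cat.), dioxane, 100 °C
Reagents that add atoms: none
Why: DDQ dehydrogenation of an enone (hydride abstraction from the dienol) gives the cross-conjugated dienone because the quaternary C4 blocks aromatisation, and no stereocentre is involved.

**Step 2**
Reactants: 3 (1R,5S)-6,6-dimethylbicyclo[3.1.1]heptan-2-one
Product: 4 methyl (1R,5R)-6,6-dimethyl-2-oxobicyclo[3.1.1]heptane-3-carboxylate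
Conditions: NaH (2.2 equiv), (MeO)2CO, THF, 65 °C; then AcOH
Reagents that add atoms: dimethyl carbonate, COC(=O)OC
Why: Crossed Claisen condensation goes only at C3 because the other α-carbon is a bridgehead, so the ester lands on the future C8 while the pinane C5 (future C13) is untouched (C3 is a labile keto/enol centre).

**Step 3**
Reactants: 4 methyl (1R,5R)-6,6-dimethyl-2-oxobicyclo[3.1.1]heptane-3-carboxylate
Product: 6 methyl (5R)-2-oxo-5-(prop-1-en-2-yl)cyclohexane-1-carboxylate, via enol acetate 5 (not isolated)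
Conditions: Zn(OAc)2 (0.2 equiv), BF3·OEt2 (0.5 equiv), Ac2O, 0 → 25 °C; then K2CO3 (cat.), MeOH, 0 °C
Reagents that add atoms: none
Why: Lewis acid-promoted cyclobutane fragmentation of the Grob type, as known for nopinones, breaks the strained bond between the bridgehead α-carbon and CMe2, the tertiary cation loses a proton to give the isopropenyl group, the enol is caught as its acetate and freed by methanolysis; the untouched pinane C5 becomes C13 with the R configuration.

**Step 4**
Reactants: 6 methyl (5R)-2-oxo-5-(prop-1-en-2-yl)cyclohexane-1-carboxylate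
Product: 7 methyl (5R)-5-(prop-1-en-2-yl)-2-{[(trifluoromethyl)sulfonyl]oxy}cyclohex-1-ene-1-carboxylate
Conditions: Tf2O, i-Pr2NEt, CH2Cl2, −78 °C
Reagents that add atoms: trifluoromethanesulfonic anhydride, O=S(=O)(OS(=O)(=O)C(F)(F)F)C(F)(F)F
Why: O-sulfonylation of the β-keto ester enol (enol triflate formation) fixes the C8=C9 double bond and makes C9 an electrophilic β-carbon.

**Step 5**
Reactants: 7 methyl (5R)-5-(prop-1-en-2-yl)-2-{[(trifluoromethyl)sulfonyl]oxy}cyclohex-1-ene-1-carboxylate
Product: 8 methyl (5R)-5-(3-hydroxyprop-1-en-2-yl)-2-{[(trifluoromethyl)sulfonyl]oxy}cyclohex-1-ene-1-carboxylate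
Conditions: SeO2 (0.3 equiv), t-BuOOH (3 equiv), CH2Cl2, 25 °C
Reagents that add atoms: tert-butyl hydroperoxide, CC(C)(C)OO; selenium dioxide, O=[Se]=O
Why: Riley allylic oxidation (ene reaction then 2,3-sigmatropic shift) attacks the methyl group of the only electron-rich alkene, the enol triflate double bond being too electron-poor to react.

**Step 6**
Reactants: 8 methyl (5R)-5-(3-hydroxyprop-1-en-2-yl)-2-{[(trifluoromethyl)sulfonyl]oxy}cyclohex-1-ene-1-carboxylate
Product: 9 2-[(1R)-3-(methoxycarbonyl)-4-{[(trifluoromethyl)sulfonyl]oxy}cyclohex-3-en-1-yl]prop-2-enoic acid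
Conditions: TEMPO (0.2 equiv), PhI(OAc)2 (2.5 equiv), MeCN/H2O, 25 °C
Reagents that add atoms: water, O
Why: Oxoammonium (TEMPO) oxidation in wet acetonitrile takes the primary allylic alcohol through the aldehyde hydrate to the 2-substituted acrylic acid without touching the enol triflate.

**Step 7**
Reactants: 9 2-[(1R)-3-(methoxycarbonyl)-4-{[(trifluoromethyl)sulfonyl]oxy}cyclohex-3-en-1-yl]prop-2-enoic acid
Product: 10 (2R)-2-[(1R)-3-(methoxycarbonyl)-4-{[(trifluoromethyl)sulfonyl]oxy}cyclohex-3-en-1-yl]propanoic acid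
Conditions: H2 (50 atm), Ru(OAc)2[(R)-H8-BINAP] (1 mol %), MeOH, 25 °C
Reagents that add atoms: none
Why: Carboxylate-directed Noyori asymmetric hydrogenation of a 2-alkylacrylic acid sets C16 as R under ligand control (the (R)-ligand by analogy with 2-arylpropanoic acids), while the tetrasubstituted electron-poor enol triflate alkene is inert.

**Step 8**
Reactants: 2 4,4-dimethylcyclohexa-2,5-dien-1-one; 11 (chloromethyl)(dimethyl)(propan-2-yloxy)silane; 10 (2R)-2-[(1R)-3-(methoxycarbonyl)-4-{[(trifluoromethyl)sulfonyl]oxy}cyclohex-3-en-1-yl]propanoic acid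
Product: 14 (2R)-2-[(1R)-4-[(1S,6R)-6-{[dimethyl(propan-2-yloxy)silyl]methyl}-5,5-dimethyl-2-oxocyclohex-3-en-1-yl]-3-(methoxycarbonyl)cyclohex-3-en-1-yl]propanoic acid, via Grignard reagent 12 (not isolated), via magnesium enolate 13 (not isolated)
Conditions: 11, Mg, THF, 25 °C; CuBr·SMe2 (5 mol %), (R)-1-[(S)-2-(diphenylphosphino)ferrocenyl]ethyldicyclohexylphosphine (6 mol %), t-BuOMe, −78 °C, slow addition of 2; then 10 premixed with LiN(SiMe3)2 (2.1 equiv), THF/DMPU, −78 → 0 °C; dilute aq. HCl
Reagents that add atoms: none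
Why: Proposed new method: a copper-catalysed asymmetric conjugate addition of the hydroxymethyl-equivalent Grignard reagent desymmetrises the prochiral dienone and sets C5 by ligand control (the mirror-image ligand is used if the sense is opposite), and the regiodefined magnesium enolate then adds to C9 of the β-triflyloxy enoate and expels triflate (addition–elimination) to forge C9–C10; the closest known reactions are monovalent copper/ferrocenyl-diphosphine Grignard additions to cyclic enones, CuI-catalysed 1,4-additions of this same Grignard reagent, electrophilic trapping of the resulting enolates and enolate substitution of β-sulfonyloxy enoates; C10 is an epimerisable centre (drawn trans to C6) that is reset in step 9, and any minor enantiomer of ring A ends as a separable diastereomer because 10 is a single enantiomer.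

**Step 9**
Reactants: 14 (2R)-2-[(1R)-4-[(1S,6R)-6-{[dimethyl(propan-2-yloxy)silyl]methyl}-5,5-dimethyl-2-oxocyclohex-3-en-1-yl]-3-(methoxycarbonyl)cyclohex-3-en-1-yl]propanoic acid
Product: 18 (2R)-2-[(1S,2R,5S,7'R)-8,8-dimethyl-1',3-dioxo-5',6',7',8'-tetrahydro-1'H,3'H-spiro[6-oxabicyclo[3.2.1]octane-2,4'-isochromen]-7'-yl]propanoic acid, via primary alcohol 15 (not isolated), via bridged ketone 16 (not isolated), via hydroxymethyl ketone 17 (not isolated)
Conditions: 30% aq. H2O2, KF, KHCO3, THF/MeOH, 25 °C; Na2S2O3; then 37% aq. CH2O, K2CO3, 25 → 40 °C; dilute aq. HCl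
Reagents that add atoms: hydrogen peroxide, OO; formaldehyde, C=O
Why: Tamao oxidation frees the C6 alcohol, which closes the ether ring by 5-exo oxa-Michael addition to C3 of the enone as in the biogenesis (C3 is fixed by C5 because the bridge must be cis), the doubly activated C10–H then undergoes aldol hydroxymethylation on the only face that leaves the bulky C9 substituent equatorial (anti to the bridge, setting C10), and the C20 alcohol is trapped by lactonisation onto the cis-disposed C7 ester, which also drains the reversible aldol.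

**Step 10**
Reactants: 18 (2R)-2-[(1S,2R,5S,7'R)-8,8-dimethyl-1',3-dioxo-5',6',7',8'-tetrahydro-1'H,3'H-spiro[6-oxabicyclo[3.2.1]octane-2,4'-isochromen]-7'-yl]propanoic acid
Product: 19 (2R)-2-[(1S,2S,4'aR,5S,7'R,8'aS)-8,8-dimethyl-1',3-dioxo-octahydro-1'H-spiro[6-oxabicyclo[3.2.1]octane-2,4'-isochromen]-7'-yl]propanoic acid
Conditions: SmI2 (2.5 equiv), HMPA, t-BuOH, THF, −78 °C; aq. NH4Cl
Reagents that add atoms: none
Why: Samarium diiodide conjugate reduction (single-electron transfer to the unsaturated lactone) protonates C9 axially on ring C so that the spiro carbon stays equatorial and 1,4-trans to the equatorial C13 side chain, then protonates the samarium enolate kinetically at the ring-fusion carbon C8 to give the cis-fused lactone (as in kinetic protonation of 1-decalone enolates), while the hindered α-quaternary ketone survives at −78 °C.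

**Compound list**
1 | 4,4-dimethylcyclohex-2-en-1-one | CC1(C)CCC(=O)C=C1 | starting material
2 | 4,4-dimethylcyclohexa-2,5-dien-1-one | CC1(C)C=CC(=O)C=C1 | intermediate
3 | (1R,5S)-6,6-dimethylbicyclo[3.1.1]heptan-2-one, (+)-nopinone | CC1(C)[C@H]2CCC(=O)[C@@H]1C2 | starting material
4 | methyl (1R,5R)-6,6-dimethyl-2-oxobicyclo[3.1.1]heptane-3-carboxylate (C3 epimers and enol) | CC1(C)[C@H]2CC(C(=O)OC)C(=O)[C@@H]1C2 | intermediate
5 | methyl (5R)-2-acetoxy-5-(prop-1-en-2-yl)cyclohex-1-ene-1-carboxylate (not isolated) | CC(=C)[C@@H]1CCC(OC(C)=O)=C(C1)C(=O)OC | intermediate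
6 | methyl (5R)-2-oxo-5-(prop-1-en-2-yl)cyclohexane-1-carboxylate (keto/enol mixture, C1 labile) | CC(=C)[C@@H]1CCC(=O)C(C1)C(=O)OC | intermediate
7 | methyl (5R)-5-(prop-1-en-2-yl)-2-{[(trifluoromethyl)sulfonyl]oxy}cyclohex-1-ene-1-carboxylate | CC(=C)[C@@H]1CCC(OS(=O)(=O)C(F)(F)F)=C(C1)C(=O)OC | intermediate
8 | methyl (5R)-5-(3-hydroxyprop-1-en-2-yl)-2-{[(trifluoromethyl)sulfonyl]oxy}cyclohex-1-ene-1-carboxylate | C=C(CO)[C@@H]1CCC(OS(=O)(=O)C(F)(F)F)=C(C1)C(=O)OC | intermediate
9 | 2-[(1R)-3-(methoxycarbonyl)-4-{[(trifluoromethyl)sulfonyl]oxy}cyclohex-3-en-1-yl]prop-2-enoic acid | C=C(C(=O)O)[C@@H]1CCC(OS(=O)(=O)C(F)(F)F)=C(C1)C(=O)OC | intermediate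
10 | (2R)-2-[(1R)-3-(methoxycarbonyl)-4-{[(trifluoromethyl)sulfonyl]oxy}cyclohex-3-en-1-yl]propanoic acid | C[C@@H](C(=O)O)[C@@H]1CCC(OS(=O)(=O)C(F)(F)F)=C(C1)C(=O)OC | intermediate
11 | (chloromethyl)(dimethyl)(propan-2-yloxy)silane | ClC[Si](C)(C)OC(C)C | starting material
12 | {[dimethyl(propan-2-yloxy)silyl]methyl}magnesium chloride (not isolated) | CC(C)O[Si](C)(C)C[Mg]Cl | intermediate
13 | chloromagnesium enolate (C1=C10) of (5R)-5-{[dimethyl(propan-2-yloxy)silyl]methyl}-4,4-dimethylcyclohex-2-en-1-one (not isolated) | CC(C)O[Si](C)(C)C[C@@H]1C=C(O[Mg]Cl)C=CC1(C)C | intermediate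
14 | (2R)-2-[(1R)-4-[(1S,6R)-6-{[dimethyl(propan-2-yloxy)silyl]methyl}-5,5-dimethyl-2-oxocyclohex-3-en-1-yl]-3-(methoxycarbonyl)cyclohex-3-en-1-yl]propanoic acid (C10 epimers interconvert; trans epimer drawn) | C[C@@H](C(=O)O)[C@@H]1CCC(=C(C1)C(=O)OC)[C@H]1C(=O)C=CC(C)(C)[C@@H]1C[Si](C)(C)OC(C)C | intermediate
15 | (2R)-2-[(1R)-4-[(1S,6R)-6-(hydroxymethyl)-5,5-dimethyl-2-oxocyclohex-3-en-1-yl]-3-(methoxycarbonyl)cyclohex-3-en-1-yl]propanoic acid (not isolated) | C[C@@H](C(=O)O)[C@@H]1CCC(=C(C1)C(=O)OC)[C@H]1C(=O)C=CC(C)(C)[C@@H]1CO | intermediate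
16 | (2R)-2-[(1R)-4-[(1R,2R,5S)-8,8-dimethyl-3-oxo-6-oxabicyclo[3.2.1]octan-2-yl]-3-(methoxycarbonyl)cyclohex-3-en-1-yl]propanoic acid (not isolated) | C[C@@H](C(=O)O)[C@@H]1CCC(=C(C1)C(=O)OC)[C@@H]1C(=O)C[C@@H]2OC[C@H]1C2(C)C | intermediate
17 | (2R)-2-[(1R)-4-[(1S,2R,5S)-2-(hydroxymethyl)-8,8-dimethyl-3-oxo-6-oxabicyclo[3.2.1]octan-2-yl]-3-(methoxycarbonyl)cyclohex-3-en-1-yl]propanoic acid (not isolated) | C[C@@H](C(=O)O)[C@@H]1CCC(=C(C1)C(=O)OC)[C@]1(CO)C(=O)C[C@@H]2OC[C@H]1C2(C)C | intermediate
18 | (2R)-2-[(1S,2R,5S,7'R)-8,8-dimethyl-1',3-dioxo-5',6',7',8'-tetrahydro-1'H,3'H-spiro[6-oxabicyclo[3.2.1]octane-2,4'-isochromen]-7'-yl]propanoic acid (C8=C9 unsaturated spiro-lactone; 3S,5S,10R,13R,16R) | C[C@@H](C(=O)O)[C@@H]1CCC2=C(C1)C(=O)OC[C@]21C(=O)C[C@@H]2OC[C@H]1C2(C)C | intermediate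
19 | (2R)-2-[(1S,2S,4'aR,5S,7'R,8'aS)-8,8-dimethyl-1',3-dioxo-octahydro-1'H-spiro[6-oxabicyclo[3.2.1]octane-2,4'-isochromen]-7'-yl]propanoic acid, CNP0152427.1 (3S,5S,8S,9R,10S,13R,16R) | C[C@@H](C(=O)O)[C@@H]1CC[C@@H]2[C@H](C1)C(=O)OC[C@]21C(=O)C[C@@H]2OC[C@H]1C2(C)C | target

**Step count and risks**
Total steps: 10. Longest linear sequence: 9 steps (3 → 4 → 6 → 7 → 8 → 9 → 10 → 14 → 18 → 19).

The three steps most likely to fail:

Step 8 (three-component union). The magnesium enolate may be too sluggish toward the tetrasubstituted β-triflyloxy enoate, or may be consumed by proton transfer. The fallback sets out from 2 and 11 and separates bond formation into a conjugate addition and a cross-coupling. The copper-catalysed asymmetric addition is quenched with aqueous NH4Cl and the product is isolated as (5R)-5-{[dimethyl(propan-2-yloxy)silyl]methyl}-4,4-dimethylcyclohex-2-en-1-one F1. Because C4 is quaternary, C10 is the only enolisable position, so LiN(SiMe3)2 (2.2 equiv) gives cleanly the lithium enolate of this enone F2. This is joined to 10 by palladium-catalysed α-alkenylation (Pd2(dba)3, XPhos, THF, 50 °C): zerovalent palladium inserts into the C–OTf bond, the enolate transmetalates and reductive elimination forms C9–C10. The fallback comes back to the route at 14.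

Step 9 (one-flask cascade). Peroxide may attack the enone before the alcohol closes, or the bridged ketone may be hydroxymethylated at C2 or with poor face selectivity. The fallback sets out from 14 and reverses the order of the two heterocyclisations. Aqueous CH2O and K2CO3 on 14 give, by attack anti to the C5 silylmethyl group, the silyl-bearing hydroxymethyl ketone (2R)-2-[(1R)-4-[(1R,6S)-1-(hydroxymethyl)-6-{[dimethyl(propan-2-yloxy)silyl]methyl}-5,5-dimethyl-2-oxocyclohex-3-en-1-yl]-3-(methoxycarbonyl)cyclohex-3-en-1-yl]propanoic acid F3. This lactonises to the isolable silyl enone spiro-lactone F4. Tamao oxidation (H2O2, KF, KHCO3) then gives the hydroxy enone spiro-lactone F5, which undergoes the oxa-Michael closure in the same flask as the last ring-forming event. The fallback comes back to the route at 18.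

Step 10 (reduction). The ketone may be reduced competitively, or protonation may give the C9 epimer or the trans-fused lactone. The fallback sets out from 18 and replaces electron transfer by carboxylate-directed homogeneous hydrogenation with [Rh(C7H8)(Ph2P(CH2)4PPh2)]BF4 under H2 (70 atm) in CH2Cl2. The C15 carboxylate binds the cationic rhodium and both hydrogens are delivered syn to the side chain, which is the face required at C8 and C9; syn addition also guarantees the cis ring fusion. The fallback creates no new compound (entry F0) and comes back to the route at 19.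

**Further compounds**
F1 | step 8 | (5R)-5-{[dimethyl(propan-2-yloxy)silyl]methyl}-4,4-dimethylcyclohex-2-en-1-one | CC(C)O[Si](C)(C)C[C@@H]1CC(=O)C=CC1(C)C
F2 | step 8 | lithium enolate (C1=C10) of F1 | CC(C)O[Si](C)(C)C[C@@H]1C=C(O[Li])C=CC1(C)C
F3 | step 9 | (2R)-2-[(1R)-4-[(1R,6S)-1-(hydroxymethyl)-6-{[dimethyl(propan-2-yloxy)silyl]methyl}-5,5-dimethyl-2-oxocyclohex-3-en-1-yl]-3-(methoxycarbonyl)cyclohex-3-en-1-yl]propanoic acid | C[C@@H](C(=O)O)[C@@H]1CCC(=C(C1)C(=O)OC)[C@]1(CO)C(=O)C=CC(C)(C)[C@@H]1C[Si](C)(C)OC(C)C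
F4 | step 9 | silyl enone spiro-lactone (18 with an open ether bridge: C2=C3 enone and C6 as CH2SiMe2(OiPr)) | C[C@@H](C(=O)O)[C@@H]1CCC2=C(C1)C(=O)OC[C@]21C(=O)C=CC(C)(C)[C@@H]1C[Si](C)(C)OC(C)C
F5 | step 9 | hydroxy enone spiro-lactone (18 with an open ether bridge: C2=C3 enone and C6 as CH2OH) | C[C@@H](C(=O)O)[C@@H]1CCC2=C(C1)C(=O)OC[C@]21C(=O)C=CC(C)(C)[C@@H]1CO
F0 | step 10 | none | none
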